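**Plan**
1. Cuts: the benzene ring is opened at C3a–C4 (retro-6π) and re-tied C4–C7 (retro-4π) to give a cyclobutenone. Then C7–C7a (sp3–sp2 coupling) and C5–O (vinylogous acyl substitution) are cut. The C15 chain is not cut.
2. Enabling feature: ring atoms C4(OH)–C5(O-chain)–C6(OMe)–C7(H) are the four carbons of squaric acid at the levels C=O / enol ether / enol ether / CHCl. C7a=C3a together with C1, O2 and C3 is an intact butenolide ring.
3. Forward, chain: (2E,6E)-farnesyl acetate is hydrated at C10=C11 only, acetylated, and freed at O1.
4. Forward, four-membered ring: dimethyl squarate is monoketalised and the chain alcohol displaces the β-OMe. Reduction and ketal hydrolysis then transpose the carbonyl so that the chain sits α, and OH is exchanged for Cl.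
5. Last step: coupling with 3-stannylbutenolide and a 4π/6π cascade build the benzene ring onto the lactone ring. The 4-OH is released free, so no arene protecting group is needed.
6. Stereochemistry: there are no stereocentres. Both E olefins come from farnesyl acetate and are never touched.

Key step: step 10

Assumption: the target has no stereocentre, so the stereochemical task is the (2E,6E) geometry only; sp3 centres of intermediates are racemic and are erased later.
Notation: RO = [(2E,6E)-11-acetoxy-3,7,11-trimethyldodeca-2,6-dien-1-yl]oxy; C1–C7a is the isobenzofuran-1(3H)-one numbering of the target.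

**Step 1**
Reactants: 1 (2E,6E)-farnesyl acetate
Product: 2 (2E,6E)-10-bromo-11-hydroxy-3,7,11-trimethyldodeca-2,6-dien-1-yl acetate (racemic)
Conditions: NBS (1.1 equiv), THF–H2O, 0 °C
Reagents that add atoms: N-bromosuccinimide, O=C1CCC(=O)N1Br; water, O
Why: Halohydrin formation in aqueous medium should take the terminal, least hindered C10=C11 bond (C2=C3 is deactivated by the allylic acetate), with water opening the bromonium ion at the tertiary carbon; the C10 centre forms racemic and is removed in step 2.

**Step 2**
Reactants: 2 bromohydrin acetate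
Product: 4 (2E,6E)-3,7,11-trimethyldodeca-2,6-diene-1,11-diol, via epoxy alcohol 3 (not isolated)
Conditions: LiAlH4 (excess), THF, 0 °C → reflux; Rochelle salt work-up
Reagents that add atoms: none
Why: The deprotonated bromohydrin closes to the epoxide and hydride opens it by SN2 at the less substituted C10 (epoxide reduction), leaving the tertiary alcohol, while the acetate is reduced off and the isolated olefins are inert.

**Step 3**
Reactants: 4 diol
Product: 5 (2E,6E)-3,7,11-trimethyldodeca-2,6-diene-1,11-diyl diacetate
Conditions: Ac2O, Et3N, DMAP (cat.), CH2Cl2, rt → 40 °C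
Reagents that add atoms: acetic anhydride, CC(=O)OC(C)=O
Why: DMAP-catalysed acyl transfer acetylates the primary and, more slowly, the hindered tertiary hydroxyl under non-ionising conditions.

**Step 4**
Reactants: 5 diacetate
Product: 6 (2E,6E)-11-acetoxy-3,7,11-trimethyldodeca-2,6-dien-1-ol
Conditions: K2CO3 (cat.), MeOH, 0 °C
Reagents that add atoms: none
Why: Base-catalysed methanolysis (transesterification) discriminates sterically, so the primary allylic acetate should be cleaved well before the tertiary one.

**Step 5**
Reactants: 7 dimethyl squarate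
Product: 8 2,3,4,4-tetramethoxycyclobut-2-en-1-one
Conditions: MeOTMS (2.2 equiv), TMSOTf (cat.), CH2Cl2, −78 → 0 °C
Reagents that add atoms: methoxytrimethylsilane, CO[Si](C)(C)C
Why: Noyori-type acetalisation should stop at the monoketal because the remaining carbonyl is then a deactivated vinylogous ester.

**Step 6**
Reactants: 6 chain alcohol; 8 squarate monoketal
Product: 9 3-(RO)-2,4,4-trimethoxycyclobut-2-en-1-one
Conditions: 6, LiHMDS (1.0 equiv), THF, −78 °C; then 8 (1.5 equiv), −78 → −20 °C
Reagents that add atoms: none
Why: In this addition–elimination (vinylogous transesterification) the alkoxide can only attack C3, the β-carbon of the single enone, and expel methoxide, since the α-OMe and the ketal OMe groups are not displaceable; sparingly soluble LiOMe should pull the equilibrium.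

**Step 7**
Reactants: 9 chain-bearing ketal enone
Product: 11 2-(RO)-4-hydroxy-3-methoxycyclobut-2-en-1-one (racemic), via cyclobutenol ketal 10 (not isolated)
Conditions: LiAlH(Ot-Bu)3, THF, −78 → −20 °C; aq. work-up; then 10% aq. oxalic acid on SiO2, CH2Cl2, 0 °C
Reagents that add atoms: water, O
Why: 1,2-Hydride reduction followed by mild acetal hydrolysis is a 1,2-carbonyl transposition that makes the chain-bearing carbon the α-carbon of the new enone; both termini of the dialkoxyallyl cation give the same ketone on hydration, the acetate is untouched by this hydride, and the carbinol centre is racemic and erased in step 10.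

**Step 8**
Reactants: 11 4-hydroxycyclobutenone
Product: 12 4-chloro-2-(RO)-3-methoxycyclobut-2-en-1-one (racemic)
Conditions: SOCl2, 2,6-lutidine, CH2Cl2, −30 → 0 °C; used without delay
Reagents that add atoms: thionyl chloride, O=S(Cl)Cl
Why: Chlorodehydroxylation through the chlorosulfite under buffered, cold conditions should give the conjugated 4-chloride while sparing the olefins and the tertiary acetate from acid.

**Step 9**
Reactants: 13 methyl 4-hydroxybut-2-ynoate
Product: 15 3-(tributylstannyl)furan-2(5H)-one, via hydrostannation adduct 14 (not isolated)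
Conditions: Bu3SnH, Pd(PPh3)4 (cat.), THF, 0 °C → rt; then PPTS (cat.), rt
Reagents that add atoms: tributyltin hydride, CCCC[SnH](CCCC)CCCC
Why: Pd(0)-catalysed syn-hydrostannation of an ynoate places tin α to the ester and sets CO2Me and CH2OH cis, so the adduct lactonises.

**Step 10**
Reactants: 12 4-chlorocyclobutenone; 15 3-stannylbutenolide
Product: 19 farnesylemefuranone F, via coupled cyclobutenone 16 (not isolated), via dienylketene 17 (not isolated), via cyclohexadienone 18 (not isolated)
Conditions: Pd2(dba)3 (cat.), P(2-furyl)3 (cat.), CuI (cat.), 1,4-dioxane, 50 °C, then 100 °C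
Reagents that add atoms: none
Why: Oxidative addition of Pd(0) into the activated C4–Cl bond of 12, Cu(I)-assisted transmetallation from 15 and reductive elimination make the C7–C7a bond (Stille coupling) and give 16. At 100 °C the strained ring of 16 opens by a reversible conrotatory 4π electrocyclic reaction (its C1–C4 bond) to dienylketene 17, whose ketene carbon closes onto C-β of the butenolide by a disrotatory 6π electrocyclisation (C3a–C4 bond, the only ring closed, six-membered) to 18, which enolises irreversibly to the phenol. The closest known reaction type is the phenol synthesis from 4-chlorocyclobutenones and alkenylstannanes, which includes α-stannyl enones as acceptor-substituted partners. No lasting stereocentre is made, since C4 of 16 and C3a of 18 are erased on aromatisation; only the ketene isomer with the butenolide turned inward can cyclise, while the outward isomer returns to 16. The step needs positional fidelity, which the substrates secure: the ring order C=O, C–OR, C–OMe, CH–Cl of 12 is copied into C4–OH, C5–OR, C6–OMe, C7–H, and tin on C-α of 15 puts the lactone C=O on C7a and the CH2 on C3a. It also needs chemoselectivity for C–Cl over the trisubstituted allyl ether and the non-allylic tertiary acetate, which the much faster oxidative addition of the α-keto allylic chloride should provide.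

**Compound list**
1 | (2E,6E)-farnesyl acetate | CC(=O)OC/C=C(\C)CC/C=C(\C)CCC=C(C)C | starting material
2 | (2E,6E)-10-bromo-11-hydroxy-3,7,11-trimethyldodeca-2,6-dien-1-yl acetate (racemic) | CC(=O)OC/C=C(\C)CC/C=C(\C)CCC(Br)C(C)(C)O | intermediate
3 | (2E,6E)-10,11-epoxy-3,7,11-trimethyldodeca-2,6-dien-1-ol (racemic, not isolated) | OC/C=C(\C)CC/C=C(\C)CCC1OC1(C)C | intermediate
4 | (2E,6E)-3,7,11-trimethyldodeca-2,6-diene-1,11-diol | OC/C=C(\C)CC/C=C(\C)CCCC(C)(C)O | intermediate
5 | (2E,6E)-3,7,11-trimethyldodeca-2,6-diene-1,11-diyl diacetate | CC(=O)OC/C=C(\C)CC/C=C(\C)CCCC(C)(C)OC(C)=O | intermediate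
6 | (2E,6E)-11-acetoxy-3,7,11-trimethyldodeca-2,6-dien-1-ol | OC/C=C(\C)CC/C=C(\C)CCCC(C)(C)OC(C)=O | intermediate
7 | dimethyl squarate (3,4-dimethoxycyclobut-3-ene-1,2-dione) | COC1=C(OC)C(=O)C1=O | starting material
8 | 2,3,4,4-tetramethoxycyclobut-2-en-1-one | COC1=C(OC)C(OC)(OC)C1=O | intermediate
9 | 3-(RO)-2,4,4-trimethoxycyclobut-2-en-1-one | COC1=C(OC/C=C(\C)CC/C=C(\C)CCCC(C)(C)OC(C)=O)C(OC)(OC)C1=O | intermediate
10 | 3-(RO)-2,4,4-trimethoxycyclobut-2-en-1-ol (racemic, not isolated) | COC1=C(OC/C=C(\C)CC/C=C(\C)CCCC(C)(C)OC(C)=O)C(OC)(OC)C1O | intermediate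
11 | 2-(RO)-4-hydroxy-3-methoxycyclobut-2-en-1-one (racemic) | COC1=C(OC/C=C(\C)CC/C=C(\C)CCCC(C)(C)OC(C)=O)C(=O)C1O | intermediate
12 | 4-chloro-2-(RO)-3-methoxycyclobut-2-en-1-one (racemic) | COC1=C(OC/C=C(\C)CC/C=C(\C)CCCC(C)(C)OC(C)=O)C(=O)C1Cl | intermediate
13 | methyl 4-hydroxybut-2-ynoate | COC(=O)C#CCO | starting material
14 | methyl (E)-4-hydroxy-2-(tributylstannyl)but-2-enoate (not isolated) | COC(=O)/C(=C\CO)[Sn](CCCC)(CCCC)CCCC | intermediate
15 | 3-(tributylstannyl)furan-2(5H)-one | O=C1OCC=C1[Sn](CCCC)(CCCC)CCCC | intermediate
16 | 2-(RO)-3-methoxy-4-(2-oxo-2,5-dihydrofuran-3-yl)cyclobut-2-en-1-one (racemic, not isolated) | COC1=C(OC/C=C(\C)CC/C=C(\C)CCCC(C)(C)OC(C)=O)C(=O)C1C2=CCOC2=O | intermediate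
17 | 2-(RO)-3-methoxy-4-(2-oxo-2,5-dihydrofuran-3-yl)buta-1,3-dien-1-one, ketene carbon chain and butenolide cis on the C(OMe)=CH bond (not isolated) | O=C=C(OC/C=C(\C)CC/C=C(\C)CCCC(C)(C)OC(C)=O)/C(OC)=C\C1=CCOC1=O | intermediate
18 | 5-(RO)-6-methoxy-3,3a-dihydroisobenzofuran-1,4-dione (racemic, not isolated) | COC1=C(OC/C=C(\C)CC/C=C(\C)CCCC(C)(C)OC(C)=O)C(=O)C2COC(=O)C2=C1 | intermediate
19 | farnesylemefuranone F, 4-hydroxy-6-methoxy-5-(RO)isobenzofuran-1(3H)-one | COc1cc2c(c(O)c1OC/C=C(\C)CC/C=C(\C)CCCC(C)(C)OC(C)=O)COC2=O | target

**Count**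
Total steps: 10. Longest linear sequence: 8 (steps 1–4, 6–8, 10).

**Steps most likely to fail**

1. Step 10.
   - What may go wrong: slow transmetallation of the electron-poor stannane may let the chloride ionise and shed its chain, Pd(0) may attack the allyl ether, or the ketene may be intercepted by the phenol already formed.
   - Fallback (arene-based, no four-membered ring), setting out from 6: Mitsunobu etherification (PPh3, DIAD, THF, 0 °C) with commercial methyl 3,4-dihydroxy-5-methoxybenzoate (COC(=O)c1cc(O)c(O)c(OC)c1). Reaction at its more acidic 4-OH, para to the ester, should give methyl 3-hydroxy-5-methoxy-4-(RO)benzoate F1.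
   - Boronate-templated ortho-hydroxymethylation (PhB(OH)2, paraformaldehyde, cat. EtCO2H, toluene, reflux) can reach only C2, the sole free ortho position of the phenol, and should give the benzodioxaborin F2.
   - Exchange with propane-1,3-diol frees the salicyl alcohol F3, which lactonises onto the neighbouring ester. The fallback comes back to the route at 19.

2. Step 8.
   - What may go wrong: activation of the hydroxyl next to the ketone may trigger ionisation to the alkoxy-stabilised cyclobutenyl cation. Loss of the allylic chain from oxygen or allylic transposition of chloride could follow.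
   - Fallback (coupling before the ketone is unmasked), setting out from 10, now isolated: methyl chloroformate and pyridine should give the allylic methyl carbonate F4.
   - Pd(0)-catalysed allylic Stille coupling with 15 (Pd2(dba)3, P(2-furyl)3, THF, rt), at the allyl terminus that carries only H, should give the butenolidyl cyclobutene ketal F5.
   - Oxalic acid on silica then unmasks the ketone. The fallback comes back to the route at 16, which is heated on to 19.

3. Step 6.
   - What may go wrong: the reversible addition–elimination may stall, or acyl transfer from the tertiary acetate to the lithium alkoxide may scramble the chain.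
   - Fallback (regiocontrol by separation instead of by the ketal), setting out from 6 and 7: exchange on the far more electrophilic dione (7 in excess, LiHMDS, THF, −78 °C) should give the mixed squarate F6.
   - LiAlH(Ot-Bu)3 reduces either carbonyl, giving 11 together with its regioisomer F7.
   - The two are separated by chromatography, and F7 is re-oxidised (MnO2) to F6 and recycled. The fallback comes back to the route at 11.

**Further compounds**
F1 | step 10 | methyl 3-hydroxy-5-methoxy-4-(RO)benzoate | COC(=O)c1cc(O)c(OC/C=C(\C)CC/C=C(\C)CCCC(C)(C)OC(C)=O)c(OC)c1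
F2 | step 10 | methyl 7-methoxy-2-phenyl-8-(RO)-4H-1,3,2-benzodioxaborinine-5-carboxylate | COC(=O)c1cc(OC)c(OC/C=C(\C)CC/C=C(\C)CCCC(C)(C)OC(C)=O)c2OB(c3ccccc3)OCc12
F3 | step 10 | methyl 3-hydroxy-2-(hydroxymethyl)-5-methoxy-4-(RO)benzoate | COC(=O)c1cc(OC)c(OC/C=C(\C)CC/C=C(\C)CCCC(C)(C)OC(C)=O)c(O)c1CO
F4 | step 8 | 3-(RO)-2,4,4-trimethoxycyclobut-2-en-1-yl methyl carbonate (racemic) | COC(=O)OC1C(OC)=C(OC/C=C(\C)CC/C=C(\C)CCCC(C)(C)OC(C)=O)C1(OC)OC
F5 | step 8 | 3-[3-(RO)-2,4,4-trimethoxycyclobut-2-en-1-yl]furan-2(5H)-one (racemic) | COC1=C(OC/C=C(\C)CC/C=C(\C)CCCC(C)(C)OC(C)=O)C(OC)(OC)C1C2=CCOC2=O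
F6 | step 6 | 3-methoxy-4-(RO)cyclobut-3-ene-1,2-dione | COC1=C(OC/C=C(\C)CC/C=C(\C)CCCC(C)(C)OC(C)=O)C(=O)C1=O
F7 | step 6 | 4-hydroxy-2-methoxy-3-(RO)cyclobut-2-en-1-one (racemic) | COC1=C(OC/C=C(\C)CC/C=C(\C)CCCC(C)(C)OC(C)=O)C(O)C1=O
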